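All constants are invented; no experiment stands behind them.

We read these flasks at 10 h and ask how the substrate that has come through has split.

    substrate ⇌ dormant form (K1 = 0.47, k1 = 0.0018 /min)
    open intermediate + second intermediate → target (k2 = 0.0091 /M/min)
    2 open intermediate → homo product (k3 = 0.015 /M/min)
    partner → second intermediate (k4 = 0.098 /min)
    crystals ⇌ target, rate k5*(cs5 - [target]) while solid is left; crystals form when [target] > cs5 (cs5 = 0.13 M, k5 = 0.065 /min)
    substrate → open intermediate (k6 = 0.0018 /min)

| flask | substrate | partner | time | remark |
|---|---|---|---|---|
| noon | 0.20 M | 0.400 M | 10 h | everything together at the start |
| winter | 0.20 M | 0.400 M (fed, over 6.0 h) | 10 h | all else is in the flask from the start; the feed brings no volume worth counting |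
| midnight | 0.20 M (in portions, 2, over 6.0 h) | 0.400 M | 10 h | first portion at the start, last at 6.0 h |
| dusk | 0.20 M (fed, over 6.0 h) | 0.400 M | 10 h | all else is in the flask from the start; the feed brings no volume worth counting |

1. which flask leads in share of target in target plus homo product ("all alike" within 1.5 percentage points) (noon / winter / midnight / dusk / all alike)
2. share of target in target plus homo product at the end, noon
3. share of target in target plus homo product at the end, winter
4. share of target in target plus homo product at the end, midnight
5. share of target in target plus homo product at the end, dusk

- a species is counted by the substrate in it: one homo product counts as two
- amounts and yields of target count crystals too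
- two of one species on the left: rate k times its square, two consumed each time
- given per volume of solution although it is solid: crystals
- run time (noon): 10 h

Open intermediate has two exits: with second intermediate to target, or with itself to homo product, which counts two. Let X be the cross constant times [second intermediate], divided by 2 times the homo constant; at 0.400 M that is 0.121 M. X is the crossover level, the [open intermediate] at which both exits take equal substrate. With I for [open intermediate], the share at any moment is X/(X+I).

So we need I, and we count turnovers. Partner's half-life of 0.12 h is shorter than the feed, so second intermediate follows the charge. Dormant form relaxes in 2.05 h, faster than substrate opens, but by a factor of just 3.13, so substrate goes in free and lags behind the balance. As a rough figure for the whole run we take the equilibrium free part, 68.0% of the pool. On that figure the pool opens at 0.00122 /min, or 0.732 turnovers in the run. With second intermediate taken at the charge, the cross exit is treated as pseudo-first-order in open intermediate and runs at 0.00364 /min, or 2.18 turnovers.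

A two-step chain at these rates gives noon 0.0362 M at mid-run, so a share of 77.0%. Winter averages 0.280 M of second intermediate, so its level is 0.0420 M and its share 66.9%. In midnight and dusk substrate arrives on average at 3.00 h, and the chain over the remaining time gives 0.0312 M, so 79.6% for midnight and 79.6% for dusk. Our reckoning stops there, with those two level.

The forecast gave 78% for noon, 70% for winter, 82% for midnight and 80% for dusk, with midnight leading, because “splitting or feeding substrate lowers the intermediate's level”. Unlike our reckoning, it parts midnight from dusk.

The flasks gave 77.5% for noon, 68.9% for winter, 82.5% for midnight and 80.1% for dusk, so midnight leads dusk by 2.4 percentage points.

In winter, at the end of the feed at 6.00 h, open intermediate stood at 21.0% of the substrate charged and homo product at 7.08%. In midnight, at that hour, they stood at 9.47% and 1.30%. In noon at 10.0 h, 0.339 M of second intermediate puts X at 0.103 M, and I stood lower, at 0.0309 M. The neighbour of winter charged with 1.0 M of partner averages 0.700 M of second intermediate, which gives X 0.212 M, a level of 0.0259 M and a share of 89.1%; that flask ended at 87.9%.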